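Follow the Q through midnight, entry by entry. Q is the limiting reagent there, since its charge is less than the charge of Z.

| flask | Z | Q | remark | time |
|---|---|---|---|---|
| north-east | 0.0061 M | 0.0199 M | run made earlier |  |
| south | 0.090 M | 0.0199 M | run made earlier |  |
| south-west | 0.019 M | 0.014 M | run made earlier |  |
| summer | 0.019 M | 0.0120 M |  | 4.0 min |
| autumn | 0.040 M | 0.0600 M |  | 4.0 min |
| winter | 0.019 M | 0.0199 M |  | 4.0 min |
| noon | 0.0050 M | 0.00500 M |  | 4.0 min |
| midnight | 0.060 M | 0.00500 M |  | 4.0 min |

| run | time / s | G / % | Z / % |
|---|---|---|---|
| north-east | 10.0 | 3.1 | 96.2 |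
| north-east | 25.0 | 9.2 | 90.4 |
| north-east | 40.0 | 13.3 | 85.6 |
| north-east | 60.0 | 20.9 | 78.3 |
| north-east | 90.0 | 24.7 | 72.6 |
| north-east | 120 | 30.2 | 65.0 |
| south | 10.0 | 1.8 | 96.2 |
| south | 25.0 | 5.3 | 91.8 |
| south | 40.0 | 8.9 | 87.3 |
| south | 60.0 | 9.9 | 84.2 |
| south | 90.0 | 12.0 | 81.1 |
| south | 120 | 9.8 | 74.3 |
| south-west | 25.0 | 6.1 | 94.9 |
| south-west | 50.0 | 12.3 | 89.2 |
| south-west | 80.0 | 14.5 | 82.8 |
| south-west | 90.0 | 15.1 | 82.0 |
| south-west | 120 | 20.9 | 74.6 |

(scatter of a reading: 1 percentage point)

* all flasks from highest to lowest amount of G, in percent of the Z charged, at 4.0 min (summer / autumn / winter / noon / midnight)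
* the amount of G, in percent of the Z charged of the flask you put first, at 4.0 min
* the amount of G, in percent of the Z charged of the flask you put last, at 4.0 min



First I need the rate of the step that spends Q. In the north-east run Q stands in excess and the Z reading falls to 65.0% by 120 s. With Q taken at its mean, I read from this a making constant of 0.191 /M/s, with the scatter of the reading in it.

By 120 s the south run reads a loss of 0.0231 M of Z, more than its 0.0199 M of Q, so I take it that G takes a second Z. My books therefore run like this. Each Q spent takes one Z and makes one G, and each G eaten takes another Z. So Q spent is half the sum of Z lost and G standing, and I book no other entry.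

In my books making and eating both carry Z, so Z cancels, and G stops rising at a fixed ratio of G to Q, the balance ratio. South G tops at a reading of 12.0% at 90.0 s, when the books leave 0.00599 M of Q. That reads as 1.80, with the scatter of the readings in it. Its inverse, p, is the selectivity factor of my books.

Now midnight. With Z held at 0.0550 M, the Q left at 4.0 min is 8.08% of its charge. With f the fraction of Q left, my books put G at (f^p − f)/(1 − p) of the Q charged, which gives 37.5%. The remaining 54.4% of the Q charged is booked as passed through G to a second Z. The books close there, and for midnight I commit to 3.12% of the Z charged.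

The forecast orders the flasks autumn > winter > summer > noon > midnight, with 66% on top and 3.8% last; its low is higher than mine. It says: “Midnight is low because Q runs out and the excess Z dilutes the percentage, while also eating G.”

The flasks give autumn > winter > summer > noon > midnight, with 41.2% and 4.04%. The forecast's order stands and its low agrees within the margin, but the top lies under the forecast, and my midnight figure lies under the flask's.

    Z + Q → G + X (k = 0.190 /M/s)
    Q + G → D + X (k = 0.0910 /M/s)
    Q + D → L + X (k = 0.00980 /M/s)
    Z + G → J (k = 0.0690 /M/s)

In midnight at 4.00 min, G over Q stands at 6.50, above my balance ratio. G is then made at 0.420 of the rate it is used, after being made 3.50 times faster at 0.913 min, and the path through Z uses it 110 times faster than the path through Q.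

For a neighbour like midnight but with 0.013 M of Q, the same books leave 11.6% of its Q charge and give G at 9.09% of the Z charged. The computed flask holds 9.1% of its Q charge and G at 10.5% of the Z charged.

The readings were generated by integration with made-up constants, and the scatter is random.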